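## Retrosynthetic overview

1. The target comes from its di-O-methyl ether, cleaved with BBr3 in the last step.
2. Key disconnection: benzene ring B and the 20-membered macrocycle are opened together. A retro pyrone/alkyne [4+2] with CO2 put back gives an open chain. It carries a 2-pyron-3-yl group on the ring A oxygen and a but-3-ynyl arm on ring C.
3. The open chain comes from ionic reduction of a stilbene/homopropargylic alcohol. That comes from Barbier propargylation of a ring C aldehyde, made by SNAr of the ring D phenol on 4-fluorobenzaldehyde.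
4. The A–D bridge comes from a Wittig union. The pyronyl aryl ether comes from SNAr of 3-hydroxy-2-pyrone on 4-fluoro-3-methoxybenzaldehyde.
5. Ring order: rings A, D and C are bought. Ring B and the macrocycle form last, in the same operation.

Assumption: the SMILES holds no stereocentre and no double-bond descriptor, and the 20-membered ring is conformationally mobile. The target is therefore treated as achiral and no enantioselective step is needed.

## Route

Step 1
Reactants: 1 3-hydroxy-2H-pyran-2-one; 2 4-fluoro-3-methoxybenzaldehyde
Product: 3 3-methoxy-4-[(2-oxo-2H-pyran-3-yl)oxy]benzaldehyde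
Conditions: K2CO3, dry DMF, 110 °C
Reagents that add atoms: none
Why: Nucleophilic aromatic substitution (addition–elimination), in which carbonate deprotonates the acidic enolic OH of 1, the hard oxygen attacks the C–F carbon, and the para-formyl group stabilises the Meisenheimer adduct.

Step 2
Reactants: 4 3-hydroxy-4-methoxybenzyl alcohol; 3 3-methoxy-4-[(2-oxo-2H-pyran-3-yl)oxy]benzaldehyde
Product: 6 3-{4-[2-(3-hydroxy-4-methoxyphenyl)ethenyl]-2-methoxyphenoxy}-2H-pyran-2-one (E/Z mixture), via benzylphosphonium bromide 5 (not isolated)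
Conditions: PPh3·HBr, MeCN, reflux; evaporate; then 3, K2CO3, 18-crown-6 (cat.), THF, reflux
Reagents that add atoms: triphenylphosphine hydrobromide, [Br-].c1ccc(cc1)[PH+](c1ccccc1)c1ccccc1 (its P and Br atoms sit only in 5 and are gone in 6)
Why: The p-methoxybenzylic alcohol ionises under PPh3·HBr to give the phosphonium salt, and a Wittig olefination under mild solid–liquid carbonate conditions then takes the aldehyde faster than the pyrone; the alkene geometry does not matter because step 5 removes it.

Step 3
Reactants: 6 3-{4-[2-(3-hydroxy-4-methoxyphenyl)ethenyl]-2-methoxyphenoxy}-2H-pyran-2-one; 7 4-fluorobenzaldehyde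
Product: 8 4-{2-methoxy-5-[2-{3-methoxy-4-[(2-oxo-2H-pyran-3-yl)oxy]phenyl}ethenyl]phenoxy}benzaldehyde (E/Z mixture)
Conditions: Cs2CO3, 4 Å sieves, dry DMF, 80 °C
Reagents that add atoms: none
Why: Nucleophilic aromatic substitution of a strongly nucleophilic guaiacol-type phenoxide on para-formyl-activated fluoride, while ring A is no longer activated for ether exchange and dry carbonate leaves the pyrone closed.

Step 4
Reactants: 8 4-{2-methoxy-5-[2-{3-methoxy-4-[(2-oxo-2H-pyran-3-yl)oxy]phenyl}ethenyl]phenoxy}benzaldehyde
Product: 9 3-{4-[2-(3-{4-[1-hydroxybut-3-yn-1-yl]phenoxy}-4-methoxyphenyl)ethenyl]-2-methoxyphenoxy}-2H-pyran-2-one (racemic; E/Z mixture)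
Conditions: propargyl bromide, Zn dust, THF/sat. aq NH4Cl, 0 °C to rt
Reagents that add atoms: propargyl bromide, C#CCBr
Why: Barbier propargylation, in which the organozinc formed in situ adds to the aldehyde through a cyclic SE2' transition state to give the homopropargylic alcohol while lactone and stilbene stay inert; the new carbinol stereocentre forms racemic and is deleted in step 5.

Step 5
Reactants: 9 3-{4-[2-(3-{4-[1-hydroxybut-3-yn-1-yl]phenoxy}-4-methoxyphenyl)ethenyl]-2-methoxyphenoxy}-2H-pyran-2-one
Product: 10 3-{4-[2-(3-{4-(but-3-yn-1-yl)phenoxy}-4-methoxyphenyl)ethyl]-2-methoxyphenoxy}-2H-pyran-2-one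
Conditions: Et3SiH (10 equiv), TFA/CH2Cl2 1:4, 0 °C to rt
Reagents that add atoms: none
Why: Kursanov–Parnes ionic hydrogenation, in which TFA ionises the p-aryloxybenzylic alcohol and protonates the stilbene at the ring A side to give the p-methoxybenzylic cation on ring D, Et3SiH quenches both cations, and the terminal alkyne and acid-stable pyrone are not protonated under these conditions; the stereocentre and the E/Z mixture both disappear.

Step 6
Reactants: 10 3-{4-[2-(3-{4-(but-3-yn-1-yl)phenoxy}-4-methoxyphenyl)ethyl]-2-methoxyphenoxy}-2H-pyran-2-one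
Product: 12 di-O-methyl ether of the target macrocycle, via bridged bicyclic lactone 11 (not isolated)
Conditions: 1 mM in degassed 1,2-dichlorobenzene, BHT (10 mol %), sealed vessel or heated flow coil, 230 °C, 24 h
Reagents that add atoms: none
Why: An intramolecular Diels–Alder reaction of the 2-pyrone diene (C3 to C6) with the tethered terminal alkyne, followed by retro-Diels–Alder loss of CO2 from 11 (a sequence already proven for closing strained cyclophanes), builds benzene ring B and the unstrained 20-membered ring in one operation, and the substituted alkyne carbon bonds to the free C6–H terminus rather than to the aryloxy-blocked C3 terminus (sterics and the larger LUMO coefficient on the substituted alkyne carbon agree), which places the CH2CH2 arm meta to the ether oxygen; the two bridgehead stereocentres of racemic 11 vanish on aromatisation.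

Step 7
Reactants: 12 di-O-methyl ether of the target macrocycle
Product: 13 target macrocyclic bis(bibenzyl) CNP0329842.0
Conditions: BBr3 (6 equiv), CH2Cl2, −78 °C to rt; then H2O
Reagents that add atoms: none
Why: Lewis-acid aryl methyl ether cleavage, in which BBr3 binds each methoxy oxygen and bromide attacks the methyl carbon by SN2, a path closed to the two diaryl ether C(sp2)–O bonds.

## Compound list

1 | 3-hydroxy-2H-pyran-2-one | O=c1occcc1O | starting material
2 | 4-fluoro-3-methoxybenzaldehyde | COc1cc(C=O)ccc1F | starting material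
3 | 3-methoxy-4-[(2-oxo-2H-pyran-3-yl)oxy]benzaldehyde | COc1cc(C=O)ccc1Oc1cccoc1=O | intermediate
4 | 3-hydroxy-4-methoxybenzyl alcohol (isovanillyl alcohol) | COc1ccc(CO)cc1O | starting material
5 | (3-hydroxy-4-methoxybenzyl)triphenylphosphonium bromide, not isolated | COc1ccc(C[P+](c2ccccc2)(c2ccccc2)c2ccccc2)cc1O.[Br-] | intermediate
6 | 3-{4-[2-(3-hydroxy-4-methoxyphenyl)ethenyl]-2-methoxyphenoxy}-2H-pyran-2-one, E/Z mixture so no descriptor | COc1ccc(C=Cc2ccc(Oc3cccoc3=O)c(OC)c2)cc1O | intermediate
7 | 4-fluorobenzaldehyde | O=Cc1ccc(F)cc1 | starting material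
8 | 4-{2-methoxy-5-[2-{3-methoxy-4-[(2-oxo-2H-pyran-3-yl)oxy]phenyl}ethenyl]phenoxy}benzaldehyde, E/Z mixture | COc1ccc(C=Cc2ccc(Oc3cccoc3=O)c(OC)c2)cc1Oc1ccc(C=O)cc1 | intermediate
9 | homopropargylic alcohol on ring C, racemic, E/Z mixture | COc1ccc(C=Cc2ccc(Oc3cccoc3=O)c(OC)c2)cc1Oc1ccc(C(O)CC#C)cc1 | intermediate
10 | open-chain pyrone alkyne with both bridges saturated | COc1ccc(CCc2ccc(Oc3cccoc3=O)c(OC)c2)cc1Oc1ccc(CCC#C)cc1 | intermediate
11 | macrocyclic 2-oxabicyclo[2.2.2]octa-5,7-dien-3-one, racemic, not isolated; ring A oxygen on the bridgehead next to C=O, arylethyl arm on the alkene carbon next to the O-bearing bridgehead | O=C1OC2C=CC13C=C2CCc1ccc(cc1)Oc1cc(ccc1OC)CCc1ccc(O3)c(OC)c1 | intermediate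
12 | di-O-methyl ether of the target macrocycle | COc1cc2ccc1Oc1cccc(c1)CCc1ccc(cc1)Oc1cc(ccc1OC)CC2 | intermediate
13 | CNP0329842.0, macrocyclic bis(bibenzyl) diol, achiral | Oc1cc2ccc1Oc1cccc(c1)CCc1ccc(cc1)Oc1cc(ccc1O)CC2 | target

## Step count and risks

Total step count: 7. Longest linear sequence: 7 (1, 3, 6, 8, 9, 10, 12, 13).

Step 6 is the most likely to fail. A donor-substituted pyrone meets an unactivated alkyne at 1 mM, so the rate may be too low below the decomposition limit. The ortho-bridged regioisomer or oligomers may also compete. The fallback sets out from 10 and comes back at 12.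
- It keeps the ring B plus macrocycle closure but replaces the alkyne with an electron-poor, traceless alkyne equivalent.
- Semihydrogenation (H2, Pd/CaCO3 poisoned with Pb(OAc)2, quinoline, EtOAc) gives the but-3-enyl pyrone F1.
- Cross metathesis with phenyl vinyl sulfone (second-generation Hoveyda–Grubbs catalyst, CH2Cl2, 40 °C) gives the (E)-vinyl sulfone F2.
- Heating F2 at 1 mM in 1,2-dichlorobenzene with solid NaHCO3 at about 160 °C triggers a polarity-matched Diels–Alder reaction.
- The nucleophilic pyrone C6 bonds to the alkyl-bearing β-carbon and C3 bonds to the sulfonyl-bearing carbon. Loss of CO2 and benzenesulfinic acid then gives 12 with the meta pattern fixed electronically.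

Step 5 comes second. The benzylic alcohol should reduce easily, but the stilbene may resist protonation in TFA or dimerise through its cation. The fallback sets out from 9 and comes back at 12.
- Et3SiH with BF3·OEt2 in CH2Cl2 at −40 °C removes only the hydroxyl group and gives the stilbene alkyne F3.
- The pyrone/alkyne cycloaddition with CO2 loss is run on F3 and gives the macrocyclic stilbene F4.
- Catalytic hydrogenation (H2, Pd/C, EtOAc), possible once alkyne and pyrone are consumed, saturates the bridge to 12.

Step 1 comes third. The pyronolate is a weak nucleophile and may degrade at 110 °C before it displaces fluoride next to a methoxy group. The fallback sets out from 1 and comes back at 3.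
- The polar substitution is replaced by an oxidative Chan–Lam coupling of 1 with commercial (4-formyl-2-methoxyphenyl)boronic acid.
- Conditions are Cu(OAc)2, pyridine, 4 Å sieves, CH2Cl2, air, rt. The C–O bond forms by reductive elimination at copper at room temperature.
- New compounds on this way: none F0.

## Further compounds

F1 | step 6 | 3-{4-[2-(3-{4-(but-3-en-1-yl)phenoxy}-4-methoxyphenyl)ethyl]-2-methoxyphenoxy}-2H-pyran-2-one | COc1ccc(CCc2ccc(Oc3cccoc3=O)c(OC)c2)cc1Oc1ccc(CCC=C)cc1
F2 | step 6 | 3-{4-[2-(3-{4-[(3E)-4-(phenylsulfonyl)but-3-en-1-yl]phenoxy}-4-methoxyphenyl)ethyl]-2-methoxyphenoxy}-2H-pyran-2-one | COc1ccc(CCc2ccc(Oc3cccoc3=O)c(OC)c2)cc1Oc1ccc(CC/C=C/S(=O)(=O)c2ccccc2)cc1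
F3 | step 5 | 3-{4-[2-(3-{4-(but-3-yn-1-yl)phenoxy}-4-methoxyphenyl)ethenyl]-2-methoxyphenoxy}-2H-pyran-2-one, E/Z mixture | COc1ccc(C=Cc2ccc(Oc3cccoc3=O)c(OC)c2)cc1Oc1ccc(CCC#C)cc1
F4 | step 5 | macrocyclic stilbene, di-O-methyl ether with a CH=CH bridge between rings A and D, E/Z mixture | COc1cc2ccc1Oc1cccc(c1)CCc1ccc(cc1)Oc1cc(ccc1OC)C=C2
F0 | step 1 | none | none
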